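**Ligand ratio.** The flask is charged at 1.00 equivalents of incoming ligand, while the alpha run had twice that ratio, so the ligand in the flask is expected to fall further as a share of its charge.

| flask | starting complex | incoming ligand | capture agent | remark | time |
|---|---|---|---|---|---|
| alpha | 0.16 M | 0.32 M | 0.096 M | run made earlier |  |
| theta | 0.24 M | 0.32 M | 0.096 M | run made earlier |  |
| flask | 0.32 M | 0.320 M | 0.0960 M |  | 12 min |

| run | time / min | complex with one exchanged / % | complex with three exchanged / % |
|---|---|---|---|
| alpha | 0.417 | 2.6 | 0 |
| alpha | 1.00 | 6.4 | 0.4 |
| alpha | 2.00 | 11.5 | 0.1 |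
| alpha | 3.00 | 15.9 | 0 |
| alpha | 4.00 | 19.2 | 0 |
| alpha | 6.00 | 22.4 | 0.4 |
| alpha | 8.00 | 25.3 | 0 |
| theta | 0.417 | 2.9 | 0 |
| theta | 1.00 | 6.9 | 0.7 |
| theta | 2.00 | 11.9 | 0.3 |
| theta | 3.00 | 15.8 | 0.9 |
| theta | 4.00 | 18.3 | 0.7 |
| theta | 6.00 | 21.9 | 1.2 |
| theta | 8.00 | 24.6 | 0.9 |

(each reading ± 0.5 percentage points)



- equivalents of incoming ligand to starting complex, everything else as given, that leave most complex with one exchanged at 12 min
- the amount of complex with one exchanged then, in percent of the starting complex charged
- the amount of complex with one exchanged with the amounts as given

**What matters.** Complex with one exchanged at 8.00 min reads 25.3% in alpha and 24.6% in theta, 0.7 percentage points apart with a scatter of 0.5 points, so the charge of starting complex barely shows in percent. Ligand and capture agent were the same in both runs, so neither is tested.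

**Entry constant.** The mean first-minute reading gives u, the fraction of starting complex converted per minute with ligand at its charge, a pseudo-first-order constant: 0.0665 min⁻¹.

**Two rounds.** My own reckoning for the flask first holds the ligand at its charge, and exp(−ut), with t the time, leaves 45.0% of the starting complex after 12 min. The flask is charged with equal amounts, and ligand is taken to go one-for-one with starting complex, so its mean is taken as midway, 72.5% of the charge. Multiplying u by that share, which assumes a rate proportional to ligand, leaves 56.1%. Alpha's or theta's reading alone gives 57.0% or 55.2%, so the falling ligand moves the reckoned starting complex more than the choice of reading does.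

**The forecast.** “Assuming both steps scale with ligand”, it gives 26% as charged and 28% at 1.2 equiv.

**The result.**

    starting complex + incoming ligand ⇌ leaving ligand + complex with one exchanged (K = 0.830, k = 0.00390 M⁻¹ s⁻¹)
    complex with one exchanged + incoming ligand ⇌ leaving ligand + complex with two exchanged (K = 0.140, k = 9.10 × 10⁻⁴ M⁻¹ s⁻¹)
    complex with two exchanged + incoming ligand ⇌ leaving ligand + complex with three exchanged (K = 0.500, k = 0.00530 M⁻¹ s⁻¹)
    complex with three exchanged ⇌ isomer of the product (K = 0.620, k = 0.00700 s⁻¹)
    leaving ligand → by-product carried off (k = 0.00390 s⁻¹)
    complex with one exchanged + capture agent → trapped intermediate (k = 0.0180 M⁻¹ s⁻¹)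

The flask gives 26.1% of complex with one exchanged, and its best charge of ligand is 3.06 equiv, giving 42.4%. Starting complex in the flask stands at 55.1% after 12.0 min, beside the reckoned 56.1%. As charged, the capture path has a half-life for complex with one exchanged of 6.7 min, shorter than the 40 min of the forward ligand path. The neighbour flask has 1.3 M of ligand, which scales u to 0.270 min⁻¹. The first round leaves 3.91% of the starting complex, mean ligand is reckoned at 88.2% of its charge, and the second round leaves 5.74%. That flask holds more starting complex than reckoned, 11.3% after 12.0 min, with 40.7% of complex with one exchanged.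

Readings and results were computed with constants of no real substance, noise included.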